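The carbocycle of the hexahydro-1-benzofuran end group is cut at C4–C5 and C7–C7a: its C5–C6(OH)–C7 segment is a glycerol-type 1,3-dielectrophile lying between two fully substituted carbons, C4 (gem-dimethyl) and C7a (methyl, ring oxygen). In one flask (R)-epichlorohydrin is therefore attacked first by lithiated 2-methyl-1,3-dithiane (future C7a) and then by lithiated isobutyronitrile (future C4), which forms both bonds and delivers the open chain with the C6 carbinol centre in place. That centre then steers an acyloin ring closure (C7a), an alkynyl carbinol and an allene, whose cycloisomerization sets C2; a late alkynylation and lactonization attach the polyenyne.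

Key step: step 1

Remark: the bicyclic end group is numbered as a 1-benzofuran (O1, C2, C3, C3a, C4 to C7, C7a), TBSO and TESO stand for tert-butyldimethylsilyloxy and triethylsilyloxy, and (R)-epichlorohydrin, (4R,6R)-actinol and (E)-3-methylpent-2-en-4-yn-1-ol are taken as purchased in isomerically pure form.

Step 1
Reactants: 1 2-methyl-1,3-dithiane; 2 (R)-epichlorohydrin; 3 isobutyronitrile
Product: 5 (S)-4-hydroxy-2,2-dimethyl-5-(2-methyl-1,3-dithian-2-yl)pentanenitrile, via dithianyl epoxide 4 (not isolated)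
Conditions: 1, n-BuLi, THF, −30 °C; 2, −78 → 0 °C; then 3/LiN(iPr)2 (premixed, THF, −78 °C), 0 °C → rt; aq. NH4Cl
Reagents that add atoms: none
Why: Lithiated 2-methyl-1,3-dithiane (the acyl-anion form of the future C7a methyl ketone) opens the epoxide of 2 at its CH2 terminus by SN2 attack; on warming, the chlorohydrin alkoxide displaces chloride (3-exo-tet) to give the transposed epoxide 4, whose CH2 terminus is then opened by the nitrile-stabilized tertiary carbanion of 3 (future C4), so that C7–C7a and C4–C5 are both made in one flask. The closest known reaction type is the epichlorohydrin linchpin coupling of lithiated dithianes followed by epoxide opening with a second carbanion. The only ring closed here is the transient epoxide (3-exo-tet); the carbocycle itself is closed in step 5. No new stereocentre is created: the carbinol centre is carried over unchanged from (R)-epichlorohydrin and is (S) in 5 only because the CIP priorities change. The step needs attack at the epoxide rather than direct chloride displacement (which would lead to the enantiomer) and a fixed order of addition; the first is expected from the higher reactivity of the epoxide CH2 toward the dithiane anion at −78 °C, the second from adding the nitrile anion only after 4 has formed.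

Step 2
Reactants: 5 (S)-4-hydroxy-2,2-dimethyl-5-(2-methyl-1,3-dithian-2-yl)pentanenitrile
Product: 6 (S)-4-(TBSO)-2,2-dimethyl-5-(2-methyl-1,3-dithian-2-yl)pentanenitrile
Conditions: t-BuMe2SiCl, imidazole, DMF, rt
Reagents that add atoms: tert-butyldimethylsilyl chloride, CC(C)(C)[Si](C)(C)Cl
Why: Standard silylation of the secondary alcohol prevents lactol formation once the aldehyde is unveiled; no stereocentre is touched.

Step 3
Reactants: 6 (S)-4-(TBSO)-2,2-dimethyl-5-(2-methyl-1,3-dithian-2-yl)pentanenitrile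
Product: 7 (S)-4-(TBSO)-2,2-dimethyl-5-(2-methyl-1,3-dithian-2-yl)pentanal
Conditions: iBu2AlH, CH2Cl2, −78 °C; then aq. potassium sodium tartrate
Reagents that add atoms: water, O
Why: Partial reduction of the nitrile to the aluminium aldimine, hydrolysed on work-up, should give the α-quaternary, non-enolizable aldehyde while the dithioketal and silyl ether stay intact.

Step 4
Reactants: 7 (S)-4-(TBSO)-2,2-dimethyl-5-(2-methyl-1,3-dithian-2-yl)pentanal
Product: 8 (S)-4-(TBSO)-2,2-dimethyl-6-oxoheptanal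
Conditions: MeI, CaCO3, MeCN/H2O (9:1), 40 °C
Reagents that add atoms: water, O
Why: S-Methylation-assisted hydrolysis of the dithioketal under buffered conditions should release the methyl ketone without touching the aldehyde or the β-silyloxy group.

Step 5
Reactants: 8 (S)-4-(TBSO)-2,2-dimethyl-6-oxoheptanal
Product: 10 (2R,4S)-4-(TBSO)-2,6,6-trimethyl-2-(TESO)cyclohexan-1-one, via α-ketol 9 (not isolated)
Conditions: 2-(pentafluorophenyl)-6,7-dihydro-5H-pyrrolo[2,1-c][1,2,4]triazol-2-ium tetrafluoroborate (10 mol %), Et3N (20 mol %), CH2Cl2, rt; then 2,6-lutidine, Et3SiOTf, −78 → 0 °C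
Reagents that add atoms: triethylsilyl trifluoromethanesulfonate, CC[Si](CC)(CC)OS(=O)(=O)C(F)(F)F
Why: N-Heterocyclic-carbene-catalysed intramolecular crossed benzoin (aldehyde–ketone acyloin) reaction, in which the acyl-anion equivalent of the aldehyde adds to the methyl ketone through a chair with the C4 silyloxy group and the ketone methyl equatorial, should place the new tertiary C–O bond axial and trans to the C4 oxygen (2R), and the hindered alcohol is then silylated in the same flask.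

Step 6
Reactants: 10 (2R,4S)-4-(TBSO)-2,6,6-trimethyl-2-(TESO)cyclohexan-1-one
Product: 11 (1R,2R,4S)-4-(TBSO)-1-ethynyl-2,6,6-trimethyl-2-(TESO)cyclohexan-1-ol
Conditions: HC≡CMgBr, CeCl3, THF, −78 → −20 °C; aq. NH4Cl at −78 °C
Reagents that add atoms: ethynylmagnesium bromide, C#C[Mg]Br
Why: 1,2-Addition of the ethynyl organocerium reagent to the non-enolizable ketone should occur axially, anti to the axial C2–O bond and away from the axial substituents at C2 and C6 that block the equatorial path, giving the (1R) carbinol with the two oxygens cis.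

Step 7
Reactants: 11 (1R,2R,4S)-4-(TBSO)-1-ethynyl-2,6,6-trimethyl-2-(TESO)cyclohexan-1-ol
Product: 13 methyl (Sa)-4-[(2R,4S)-4-(TBSO)-2-hydroxy-2,6,6-trimethylcyclohexylidene]but-3-enoate, via allenoate triethylsilyl ether 12 (not isolated)
Conditions: MeC(OMe)3, EtCO2H (cat.), xylenes, 140 °C; then HF·pyridine, pyridine, THF, 0 °C
Reagents that add atoms: trimethyl orthoacetate, COC(C)(OC)OC
Why: Johnson–Claisen rearrangement of the ketene acetal formed at the tertiary propargylic oxygen is suprafacial, so the CH2CO2Me group arrives at the alkyne terminus on the face that carried the C1 oxygen and the carbinol configuration becomes the (Sa) allene axis; buffered fluoride then removes only the triethylsilyl group.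

Step 8
Reactants: 13 methyl (Sa)-4-[(2R,4S)-4-(TBSO)-2-hydroxy-2,6,6-trimethylcyclohexylidene]but-3-enoate
Product: 14 methyl 2-[(2S,6S,7aR)-6-(TBSO)-4,4,7a-trimethyl-2,4,5,6,7,7a-hexahydro-1-benzofuran-2-yl]acetate
Conditions: AuCl3 (5 mol %), THF, rt
Reagents that add atoms: none
Why: AuCl3-catalysed 5-endo cycloisomerization of the α-hydroxyallene, in which the tertiary hydroxyl attacks the gold-activated allene terminus within the plane of the cyclohexylidene unit, should convert the allene axis into the C2 stereocentre (side chain trans to the C7a methyl) by axis-to-centre chirality transfer.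

Step 9
Reactants: 14 methyl 2-[(2S,6S,7aR)-6-(TBSO)-4,4,7a-trimethyl-2,4,5,6,7,7a-hexahydro-1-benzofuran-2-yl]acetate
Product: 16 methyl (Z)-2-[(2R,6S,7aR)-6-(TBSO)-4,4,7a-trimethyl-2,4,5,6,7,7a-hexahydro-1-benzofuran-2-yl]-3-(trifluoromethanesulfonyloxy)prop-2-enoate, via lithium formyl-ester enolate 15 (not isolated)
Conditions: LiN(iPr)2, THF, −78 °C; HCO2Me, −78 → −40 °C; then PhNTf2, −78 °C → rt
Reagents that add atoms: methyl formate, COC=O; N-phenylbis(trifluoromethanesulfonimide), O=S(=O)(N(c1ccccc1)S(=O)(=O)C(F)(F)F)C(F)(F)F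
Why: Crossed Claisen condensation (formylation) of the ester enolate followed by O-triflation of the lithium-chelated formyl-ester enolate should give the (Z) enol triflate (triflate cis to the ester), C2 being untouched (its descriptor becomes R only through the CIP priorities).

Step 10
Reactants: 16 methyl (Z)-2-[(2R,6S,7aR)-6-(TBSO)-4,4,7a-trimethyl-2,4,5,6,7,7a-hexahydro-1-benzofuran-2-yl]-3-(trifluoromethanesulfonyloxy)prop-2-enoate
Product: 17 methyl (Z)-2-[(2R,6S,7aR)-6-hydroxy-4,4,7a-trimethyl-2,4,5,6,7,7a-hexahydro-1-benzofuran-2-yl]-3-(trifluoromethanesulfonyloxy)prop-2-enoate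
Conditions: HF·pyridine, pyridine, THF, 0 °C → rt
Reagents that add atoms: none
Why: Buffered fluoride cleavage of the secondary silyl ether should leave the enol triflate, the ester and the allylic ether intact, so that no deprotection is needed after the polyene is attached.

Step 11
Reactants: 18 (4R,6R)-4-hydroxy-2,2,6-trimethylcyclohexan-1-one ((4R,6R)-actinol)
Product: 19 (4R,6R)-4-(TBSO)-2,2,6-trimethylcyclohexan-1-one
Conditions: t-BuMe2SiCl, imidazole, DMF, rt
Reagents that add atoms: tert-butyldimethylsilyl chloride, CC(C)(C)[Si](C)(C)Cl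
Why: Standard silylation of the chiral-pool ketone, which supplies the (R) carbinol centre of the cyclohexene end group.

Step 12
Reactants: 19 (4R,6R)-4-(TBSO)-2,2,6-trimethylcyclohexan-1-one
Product: 20 (R)-4-(TBSO)-2,6,6-trimethylcyclohex-1-en-1-yl trifluoromethanesulfonate
Conditions: LiN(iPr)2, THF, −78 → 0 °C; then PhNTf2, 0 °C → rt
Reagents that add atoms: N-phenylbis(trifluoromethanesulfonimide), O=S(=O)(N(c1ccccc1)S(=O)(=O)C(F)(F)F)C(F)(F)F
Why: Deprotonation at the only enolizable position and O-triflation of the enolate give the tetrasubstituted enol triflate, erasing the C6 centre on purpose and leaving C4 untouched.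

Step 13
Reactants: 20 (R)-4-(TBSO)-2,6,6-trimethylcyclohex-1-en-1-yl trifluoromethanesulfonate; 21 (E)-3-methylpent-2-en-4-yn-1-ol
Product: 22 (R,E)-5-[4-(TBSO)-2,6,6-trimethylcyclohex-1-en-1-yl]-3-methylpent-2-en-4-yn-1-ol
Conditions: Pd(PPh3)4 (5 mol %), CuI (10 mol %), iPr2NH, THF, 50 °C
Reagents that add atoms: none
Why: Sonogashira coupling (oxidative addition of the enol triflate to zerovalent palladium, copper acetylide transmetalation, reductive elimination) joins ring and enyne with retention of the (E) alkene.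

Step 14
Reactants: 22 (R,E)-5-[4-(TBSO)-2,6,6-trimethylcyclohex-1-en-1-yl]-3-methylpent-2-en-4-yn-1-ol
Product: 24 diethyl [(R,E)-5-[4-(TBSO)-2,6,6-trimethylcyclohex-1-en-1-yl]-3-methylpent-2-en-4-yn-1-yl]phosphonate, via allylic bromide 23 (not isolated)
Conditions: PBr3, pyridine (cat.), Et2O, −20 °C; then P(OEt)3, 100 °C
Reagents that add atoms: triethyl phosphite, CCOP(OCC)OCC
Why: Bromination of the allylic alcohol and Michaelis–Arbuzov reaction with triethyl phosphite should give the allylic phosphonate needed for an (E)-selective olefination.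

Step 15
Reactants: 21 (E)-3-methylpent-2-en-4-yn-1-ol
Product: 25 (E)-3-methylpent-2-en-4-ynal
Conditions: MnO2, CH2Cl2, rt
Reagents that add atoms: none
Why: Chemoselective MnO2 oxidation of the allylic alcohol to the enal leaves the terminal alkyne and the (E) alkene untouched.

Step 16
Reactants: 25 (E)-3-methylpent-2-en-4-ynal; 26 (triphenylphosphoranylidene)acetaldehyde
Product: 27 (2E,4E)-5-methylhepta-2,4-dien-6-ynal
Conditions: toluene, 70 °C
Reagents that add atoms: none
Why: Wittig reaction of the stabilized formylmethylene ylide extends the enal by two carbons, the stabilized ylide securing the new (E) double bond.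

Step 17
Reactants: 24 diethyl [(R,E)-5-[4-(TBSO)-2,6,6-trimethylcyclohex-1-en-1-yl]-3-methylpent-2-en-4-yn-1-yl]phosphonate; 27 (2E,4E)-5-methylhepta-2,4-dien-6-ynal
Product: 28 tert-butyl{[(R)-4-[(3E,5E,7E,9E)-3,10-dimethyldodeca-3,5,7,9-tetraene-1,11-diyn-1-yl]-3,5,5-trimethylcyclohex-3-en-1-yl]oxy}dimethylsilane
Conditions: NaN(SiMe3)2, THF, −78 °C; then 27, −78 → 0 °C
Reagents that add atoms: none
Why: Horner–Wadsworth–Emmons olefination of the allylic phosphonate anion with the dienal should form the central double bond with (E) selectivity, the stabilized anion being too weakly basic to deprotonate the terminal alkyne.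

Step 18
Reactants: 28 tert-butyl{[(R)-4-[(3E,5E,7E,9E)-3,10-dimethyldodeca-3,5,7,9-tetraene-1,11-diyn-1-yl]-3,5,5-trimethylcyclohex-3-en-1-yl]oxy}dimethylsilane
Product: 29 (R)-4-[(3E,5E,7E,9E)-3,10-dimethyldodeca-3,5,7,9-tetraene-1,11-diyn-1-yl]-3,5,5-trimethylcyclohex-3-en-1-ol
Conditions: Bu4NF, THF, 0 °C → rt
Reagents that add atoms: none
Why: Fluoride-mediated desilylation frees the cyclohexenol without affecting the polyenyne.

Step 19
Reactants: 17 methyl (Z)-2-[(2R,6S,7aR)-6-hydroxy-4,4,7a-trimethyl-2,4,5,6,7,7a-hexahydro-1-benzofuran-2-yl]-3-(trifluoromethanesulfonyloxy)prop-2-enoate; 29 (R)-4-[(3E,5E,7E,9E)-3,10-dimethyldodeca-3,5,7,9-tetraene-1,11-diyn-1-yl]-3,5,5-trimethylcyclohex-3-en-1-ol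
Product: 30 methyl (2Z,6E,8E,10E,12E)-2-[(2R,6S,7aR)-6-hydroxy-4,4,7a-trimethyl-2,4,5,6,7,7a-hexahydro-1-benzofuran-2-yl]-15-[(R)-4-hydroxy-2,6,6-trimethylcyclohex-1-en-1-yl]-6,13-dimethylpentadeca-2,6,8,10,12-pentaene-4,14-diynoate
Conditions: Pd(PPh3)4 (5 mol %), CuI (10 mol %), Et3N, THF, rt, dark
Reagents that add atoms: none
Why: Sonogashira coupling of the enol triflate with the terminal alkyne should proceed with retention of the (Z) geometry and tolerate both free hydroxyls.

Step 20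
Reactants: 30 methyl (2Z,6E,8E,10E,12E)-2-[(2R,6S,7aR)-6-hydroxy-4,4,7a-trimethyl-2,4,5,6,7,7a-hexahydro-1-benzofuran-2-yl]-15-[(R)-4-hydroxy-2,6,6-trimethylcyclohex-1-en-1-yl]-6,13-dimethylpentadeca-2,6,8,10,12-pentaene-4,14-diynoate
Product: 32 (5Z)-3-[(2R,6S,7aR)-6-hydroxy-4,4,7a-trimethyl-2,4,5,6,7,7a-hexahydro-1-benzofuran-2-yl]-5-[(2E,4E,6E,8E)-11-[(R)-4-hydroxy-2,6,6-trimethylcyclohex-1-en-1-yl]-2,9-dimethylundeca-2,4,6,8-tetraen-10-yn-1-ylidene]furan-2(5H)-one (target), via enynoic acid 31 (not isolated)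
Conditions: LiOH, THF/MeOH/H2O, 0 °C → rt; AcOH to pH 5; then AgNO3 (10 mol %), MeOH, rt, dark
Reagents that add atoms: lithium hydroxide, [Li+].[OH-]
Why: Saponification followed by AgNO3-catalysed 5-exo-dig addition of the carboxylic acid to the silver-activated alkyne (anti oxymetalation, then protodemetalation) should place the ring oxygen cis to the polyene chain, giving the (Z)-ylidenebutenolide.

Compound list
1 | 2-methyl-1,3-dithiane | CC1SCCCS1 | starting material
2 | (R)-epichlorohydrin, (R)-2-(chloromethyl)oxirane | ClC[C@H]1CO1 | starting material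
3 | isobutyronitrile | CC(C)C#N | starting material
4 | (R)-2-methyl-2-(oxiran-2-ylmethyl)-1,3-dithiane | C1[C@H](O1)CC2(C)SCCCS2 | intermediate
5 | (S)-4-hydroxy-2,2-dimethyl-5-(2-methyl-1,3-dithian-2-yl)pentanenitrile | N#CC(C)(C)C[C@H](O)CC1(C)SCCCS1 | intermediate
6 | (S)-4-[(tert-butyldimethylsilyl)oxy]-2,2-dimethyl-5-(2-methyl-1,3-dithian-2-yl)pentanenitrile | N#CC(C)(C)C[C@H](O[Si](C)(C)C(C)(C)C)CC1(C)SCCCS1 | intermediate
7 | (S)-4-[(tert-butyldimethylsilyl)oxy]-2,2-dimethyl-5-(2-methyl-1,3-dithian-2-yl)pentanal | O=CC(C)(C)C[C@H](O[Si](C)(C)C(C)(C)C)CC1(C)SCCCS1 | intermediate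
8 | (S)-4-[(tert-butyldimethylsilyl)oxy]-2,2-dimethyl-6-oxoheptanal | O=CC(C)(C)C[C@H](O[Si](C)(C)C(C)(C)C)CC(C)=O | intermediate
9 | (2R,4S)-4-[(tert-butyldimethylsilyl)oxy]-2-hydroxy-2,6,6-trimethylcyclohexan-1-one (hydroxyl trans to the silyloxy group) | O=C1C(C)(C)C[C@H](O[Si](C)(C)C(C)(C)C)C[C@@]1(C)O | intermediate
10 | (2R,4S)-4-[(tert-butyldimethylsilyl)oxy]-2,6,6-trimethyl-2-[(triethylsilyl)oxy]cyclohexan-1-one | O=C1C(C)(C)C[C@H](O[Si](C)(C)C(C)(C)C)C[C@@]1(C)O[Si](CC)(CC)CC | intermediate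
11 | (1R,2R,4S)-4-[(tert-butyldimethylsilyl)oxy]-1-ethynyl-2,6,6-trimethyl-2-[(triethylsilyl)oxy]cyclohexan-1-ol (C1 and C2 oxygens cis) | C#C[C@]1(O)C(C)(C)C[C@H](O[Si](C)(C)C(C)(C)C)C[C@@]1(C)O[Si](CC)(CC)CC | intermediate
12 | methyl (Sa)-4-[(2R,4S)-4-[(tert-butyldimethylsilyl)oxy]-2,6,6-trimethyl-2-[(triethylsilyl)oxy]cyclohexylidene]but-3-enoate (CH2CO2Me on the face of the C2 oxygen) | COC(=O)CC=[C@]=C1C(C)(C)C[C@H](O[Si](C)(C)C(C)(C)C)C[C@@]1(C)O[Si](CC)(CC)CC | intermediate
13 | methyl (Sa)-4-[(2R,4S)-4-[(tert-butyldimethylsilyl)oxy]-2-hydroxy-2,6,6-trimethylcyclohexylidene]but-3-enoate | COC(=O)CC=[C@]=C1C(C)(C)C[C@H](O[Si](C)(C)C(C)(C)C)C[C@@]1(C)O | intermediate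
14 | methyl 2-[(2S,6S,7aR)-6-[(tert-butyldimethylsilyl)oxy]-4,4,7a-trimethyl-2,4,5,6,7,7a-hexahydro-1-benzofuran-2-yl]acetate | COC(=O)C[C@H]1C=C2C(C)(C)C[C@H](O[Si](C)(C)C(C)(C)C)C[C@@]2(C)O1 | intermediate
15 | lithium (Z)-2-[(2R,6S,7aR)-6-[(tert-butyldimethylsilyl)oxy]-4,4,7a-trimethyl-2,4,5,6,7,7a-hexahydro-1-benzofuran-2-yl]-3-methoxy-3-oxoprop-1-en-1-olate | [Li+].COC(=O)/C(=C\[O-])[C@H]1C=C2C(C)(C)C[C@H](O[Si](C)(C)C(C)(C)C)C[C@@]2(C)O1 | intermediate
16 | methyl (Z)-2-[(2R,6S,7aR)-6-[(tert-butyldimethylsilyl)oxy]-4,4,7a-trimethyl-2,4,5,6,7,7a-hexahydro-1-benzofuran-2-yl]-3-{[(trifluoromethyl)sulfonyl]oxy}prop-2-enoate | COC(=O)/C(=C\OS(=O)(=O)C(F)(F)F)[C@H]1C=C2C(C)(C)C[C@H](O[Si](C)(C)C(C)(C)C)C[C@@]2(C)O1 | intermediate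
17 | methyl (Z)-2-[(2R,6S,7aR)-6-hydroxy-4,4,7a-trimethyl-2,4,5,6,7,7a-hexahydro-1-benzofuran-2-yl]-3-{[(trifluoromethyl)sulfonyl]oxy}prop-2-enoate | COC(=O)/C(=C\OS(=O)(=O)C(F)(F)F)[C@H]1C=C2C(C)(C)C[C@H](O)C[C@@]2(C)O1 | intermediate
18 | (4R,6R)-4-hydroxy-2,2,6-trimethylcyclohexan-1-one ((4R,6R)-actinol) | O=C1C(C)(C)C[C@H](O)C[C@H]1C | starting material
19 | (4R,6R)-4-[(tert-butyldimethylsilyl)oxy]-2,2,6-trimethylcyclohexan-1-one | O=C1C(C)(C)C[C@H](O[Si](C)(C)C(C)(C)C)C[C@H]1C | intermediate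
20 | (R)-4-[(tert-butyldimethylsilyl)oxy]-2,6,6-trimethylcyclohex-1-en-1-yl trifluoromethanesulfonate | CC1=C(OS(=O)(=O)C(F)(F)F)C(C)(C)C[C@H](O[Si](C)(C)C(C)(C)C)C1 | intermediate
21 | (E)-3-methylpent-2-en-4-yn-1-ol | C#C/C(C)=C/CO | starting material
22 | (R,E)-5-[4-[(tert-butyldimethylsilyl)oxy]-2,6,6-trimethylcyclohex-1-en-1-yl]-3-methylpent-2-en-4-yn-1-ol | CC1=C(C#C/C(C)=C/CO)C(C)(C)C[C@H](O[Si](C)(C)C(C)(C)C)C1 | intermediate
23 | {[(R)-4-[(E)-5-bromo-3-methylpent-3-en-1-yn-1-yl]-3,5,5-trimethylcyclohex-3-en-1-yl]oxy}(tert-butyl)dimethylsilane | CC1=C(C#C/C(C)=C/CBr)C(C)(C)C[C@H](O[Si](C)(C)C(C)(C)C)C1 | intermediate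
24 | diethyl [(R,E)-5-[4-[(tert-butyldimethylsilyl)oxy]-2,6,6-trimethylcyclohex-1-en-1-yl]-3-methylpent-2-en-4-yn-1-yl]phosphonate | CC1=C(C#C/C(C)=C/CP(=O)(OCC)OCC)C(C)(C)C[C@H](O[Si](C)(C)C(C)(C)C)C1 | intermediate
25 | (E)-3-methylpent-2-en-4-ynal | C#C/C(C)=C/C=O | intermediate
26 | (triphenylphosphoranylidene)acetaldehyde | O=CC=P(c1ccccc1)(c1ccccc1)c1ccccc1 | starting material
27 | (2E,4E)-5-methylhepta-2,4-dien-6-ynal | C#C/C(C)=C/C=C/C=O | intermediate
28 | tert-butyl{[(R)-4-[(3E,5E,7E,9E)-3,10-dimethyldodeca-3,5,7,9-tetraene-1,11-diyn-1-yl]-3,5,5-trimethylcyclohex-3-en-1-yl]oxy}dimethylsilane | CC1=C(C#C/C(C)=C/C=C/C=C/C=C(C)/C#C)C(C)(C)C[C@H](O[Si](C)(C)C(C)(C)C)C1 | intermediate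
29 | (R)-4-[(3E,5E,7E,9E)-3,10-dimethyldodeca-3,5,7,9-tetraene-1,11-diyn-1-yl]-3,5,5-trimethylcyclohex-3-en-1-ol | CC1=C(C#C/C(C)=C/C=C/C=C/C=C(C)/C#C)C(C)(C)C[C@H](O)C1 | intermediate
30 | methyl (2Z,6E,8E,10E,12E)-2-[(2R,6S,7aR)-6-hydroxy-4,4,7a-trimethyl-2,4,5,6,7,7a-hexahydro-1-benzofuran-2-yl]-15-[(R)-4-hydroxy-2,6,6-trimethylcyclohex-1-en-1-yl]-6,13-dimethylpentadeca-2,6,8,10,12-pentaene-4,14-diynoate | CC1=C(C#C/C(C)=C/C=C/C=C/C=C(C)/C#C/C=C(/[C@H]2C=C3C(C)(C)C[C@H](O)C[C@@]3(C)O2)C(=O)OC)C(C)(C)C[C@H](O)C1 | intermediate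
31 | (2Z,6E,8E,10E,12E)-2-[(2R,6S,7aR)-6-hydroxy-4,4,7a-trimethyl-2,4,5,6,7,7a-hexahydro-1-benzofuran-2-yl]-15-[(R)-4-hydroxy-2,6,6-trimethylcyclohex-1-en-1-yl]-6,13-dimethylpentadeca-2,6,8,10,12-pentaene-4,14-diynoic acid | CC1=C(C#C/C(C)=C/C=C/C=C/C=C(C)/C#C/C=C(/[C@H]2C=C3C(C)(C)C[C@H](O)C[C@@]3(C)O2)C(=O)O)C(C)(C)C[C@H](O)C1 | intermediate
32 | (5Z)-3-[(2R,6S,7aR)-6-hydroxy-4,4,7a-trimethyl-2,4,5,6,7,7a-hexahydro-1-benzofuran-2-yl]-5-[(2E,4E,6E,8E)-11-[(R)-4-hydroxy-2,6,6-trimethylcyclohex-1-en-1-yl]-2,9-dimethylundeca-2,4,6,8-tetraen-10-yn-1-ylidene]furan-2(5H)-one | CC1=C(C#C/C(C)=C/C=C/C=C/C=C(C)/C=C2/C=C([C@H]3C=C4C(C)(C)C[C@H](O)C[C@@]4(C)O3)C(=O)O2)C(C)(C)C[C@H](O)C1 | target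

Total step count: 20. Longest linear sequence: 12 steps (steps 1 to 10, then 19 and 20).

Steps most likely to fail

Step 7. The mixed orthoester may not form at a tertiary carbinol wedged between two fully substituted carbons. The acid at 140 °C may also ionize the propargylic alcohol (Meyer–Schuster-type rearrangement) or strip the triethylsilyl group, after which a cyclic orthoester would block the rearrangement. The fallback replaces the orthoester Claisen by an ester-enolate Claisen and sets out from 10. The ethynylation of step 6 is quenched in the flask with Ac2O, so that the alkoxide is trapped as (1R,2R,4S)-4-(TBSO)-1-ethynyl-2,6,6-trimethyl-2-(TESO)cyclohexyl acetate F1. Treatment with LiN(iPr)2 and Me3SiCl/Et3N in THF at −78 °C and warming to 40 °C should give, by Ireland–Claisen rearrangement through the same suprafacial course, (Sa)-4-[(2R,4S)-4-(TBSO)-2,6,6-trimethyl-2-(TESO)cyclohexylidene]but-3-enoic acid F2. Esterification with Me3SiCHN2 in toluene/MeOH comes back to the route at 12, which is desilylated to 13 as in step 7.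

Step 5. The acyl-anion equivalent may form slowly at the α-quaternary aldehyde. Base-mediated aldol closure from the methyl ketone, β-elimination of the silyloxy group or poor facial selection at the ketone could then take over. The fallback is a reductive pinacol closure followed by oxidation and sets out from 8. SmI2 in THF/t-BuOH at −78 °C should close the ring through a chelated chair with methyl and silyloxy equatorial to (1S,2R,4S)-4-(TBSO)-2,6,6-trimethylcyclohexane-1,2-diol F3. Oxidation of its secondary alcohol with 1,1,1-triacetoxy-1,1-dihydro-1,2-benziodoxol-3(1H)-one (NaHCO3, CH2Cl2) comes back to the route at 9, which is silylated to 10 as in step 5.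

Step 9. The lithium ester enolate of 14 carries the ring oxygen in the β-position. β-Elimination (retro-oxa-Michael opening of the dihydrofuran, with loss of the C2 configuration on re-closure) may compete with formylation, and triflation may give an E/Z mixture. The fallback is a base-free aminomethylenation and sets out from 14. Heating with tert-butoxybis(dimethylamino)methane in toluene at 100 °C should give methyl (E)-3-(dimethylamino)-2-[(2R,6S,7aR)-6-(TBSO)-4,4,7a-trimethyl-2,4,5,6,7,7a-hexahydro-1-benzofuran-2-yl]prop-2-enoate F4. Hydrolysis with aq. AcOH/THF gives the hydrogen-bonded enol methyl (Z)-3-hydroxy-2-[(2R,6S,7aR)-6-(TBSO)-4,4,7a-trimethyl-2,4,5,6,7,7a-hexahydro-1-benzofuran-2-yl]prop-2-enoate F5. Triflation with Tf2O and iPr2NEt in CH2Cl2 at −78 °C comes back to the route at 16.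

Further compounds
F1 | step 7 | (1R,2R,4S)-4-[(tert-butyldimethylsilyl)oxy]-1-ethynyl-2,6,6-trimethyl-2-[(triethylsilyl)oxy]cyclohexyl acetate | C#C[C@]1(OC(C)=O)C(C)(C)C[C@H](O[Si](C)(C)C(C)(C)C)C[C@@]1(C)O[Si](CC)(CC)CC
F2 | step 7 | (Sa)-4-[(2R,4S)-4-[(tert-butyldimethylsilyl)oxy]-2,6,6-trimethyl-2-[(triethylsilyl)oxy]cyclohexylidene]but-3-enoic acid | OC(=O)CC=[C@]=C1C(C)(C)C[C@H](O[Si](C)(C)C(C)(C)C)C[C@@]1(C)O[Si](CC)(CC)CC
F3 | step 5 | (1S,2R,4S)-4-[(tert-butyldimethylsilyl)oxy]-2,6,6-trimethylcyclohexane-1,2-diol | O[C@H]1C(C)(C)C[C@H](O[Si](C)(C)C(C)(C)C)C[C@@]1(C)O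
F4 | step 9 | methyl (E)-3-(dimethylamino)-2-[(2R,6S,7aR)-6-[(tert-butyldimethylsilyl)oxy]-4,4,7a-trimethyl-2,4,5,6,7,7a-hexahydro-1-benzofuran-2-yl]prop-2-enoate | COC(=O)/C(=C/N(C)C)[C@H]1C=C2C(C)(C)C[C@H](O[Si](C)(C)C(C)(C)C)C[C@@]2(C)O1
F5 | step 9 | methyl (Z)-3-hydroxy-2-[(2R,6S,7aR)-6-[(tert-butyldimethylsilyl)oxy]-4,4,7a-trimethyl-2,4,5,6,7,7a-hexahydro-1-benzofuran-2-yl]prop-2-enoate | COC(=O)/C(=C\O)[C@H]1C=C2C(C)(C)C[C@H](O[Si](C)(C)C(C)(C)C)C[C@@]2(C)O1
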